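Everything rests on cutting ring C at C4a–C4, C4–C3 and O1–C2. C4 is a lone carbonyl carbon lodged between ring A (C4a) and the C3–C2 pair that bears ring B. It can therefore be supplied by CO, and C3–C2 by a terminal arylalkyne. One palladium-catalysed pot unites an ortho-iodophenol derivative, CO and the alkyne and closes the pyranone. This delivers the complete flavone skeleton with the prenyl ether already in place. The ring A partner is the mono-iodide of a symmetric 4-methoxy-3,5-bis(methoxymethoxy)phenol, used as its O-acetate. O-3 follows by C3 metalation, borylation and oxidation. The MOM groups then leave under buffered, non-protic conditions that spare the prenyl ether.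

Key step: step 6

Remark on stereochemistry: the target has no stereocentre, and its only non-aromatic alkene carries two identical methyl groups. It is therefore achiral, and no step has to control configuration.
Remark on design: the aryl prenyl ether is the fragile group. It is sensitive to Pd-allyl ionisation, electrophilic oxidants and Brønsted acid, and steps 5–8 are chosen around it. MOM = methoxymethyl, prenyl = 3-methylbut-2-en-1-yl; flavone numbering is used.

Step 1
Reactants: 1 2-methoxyresorcinol
Product: 2 2-methoxy-1,3-bis(methoxymethoxy)benzene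
Conditions: MOMCl (2.5 equiv), i-Pr2NEt (3 equiv), CH2Cl2, 0 °C → rt
Reagents that add atoms: chloromethyl methyl ether (MOMCl), COCCl
Why: Williamson-type O-alkylation of both phenols with the reactive α-chloro ether under amine base is routine, and the MOM acetals tolerate every basic, organometallic and oxidative step that follows.

Step 2
Reactants: 2 2-methoxy-1,3-bis(methoxymethoxy)benzene
Product: 4 4-methoxy-3,5-bis(methoxymethoxy)phenol, via arylboronate 3 (not isolated)
Conditions: [Ir(OMe)(cod)]2 (1.5 mol %), dtbpy (3 mol %), B2pin2 (0.7 equiv), THF, 80 °C; then 30 % aq. H2O2, aq. NaOH, 0 °C; NH4Cl work-up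
Reagents that add atoms: bis(pinacolato)diboron, CC1(C)OB(B2OC(C)(C)C(C)(C)O2)OC1(C)C (boryl group of 3 only); hydrogen peroxide, OO (phenol oxygen of 4)
Why: Sterically governed iridium-catalysed C–H borylation should attack only C5, the sole C–H without an ortho neighbour, and the peroxide-induced boron-to-oxygen aryl shift turns the boronate into the phenol in the same flask under basic conditions that leave the acetals alone.

Step 3
Reactants: 4 4-methoxy-3,5-bis(methoxymethoxy)phenol
Product: 6 2-iodo-4-methoxy-3,5-bis(methoxymethoxy)phenyl acetate, via iodophenol 5 (not isolated)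
Conditions: NIS (1.0 equiv), MeCN, −20 → 0 °C, dark; then Et3N (3 equiv), Ac2O (2 equiv), DMAP (cat.), 0 °C → rt
Reagents that add atoms: N-iodosuccinimide, O=C1CCC(=O)N1I; acetic anhydride, CC(=O)OC(C)=O
Why: Electrophilic aromatic iodination can only strike C2 or C6, which the mirror plane of 4 makes identical, so one equivalent of NIS at low temperature should give a single mono-iodide, and DMAP-catalysed acetylation in the same flask caps the air-sensitive iodophenol.

Step 4
Reactants: 7 4-hydroxybenzaldehyde; 8 prenyl bromide
Product: 9 4-(3-methylbut-2-enyloxy)benzaldehyde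
Conditions: K2CO3 (1.5 equiv), acetone, reflux
Reagents that add atoms: none
Why: Williamson ether synthesis, in which the carbonate-generated phenoxide displaces the primary allylic bromide by SN2 and the electron-poor ring disfavours C-alkylation.

Step 5
Reactants: 9 4-(3-methylbut-2-enyloxy)benzaldehyde
Product: 10 1-ethynyl-4-(3-methylbut-2-enyloxy)benzene
Conditions: dimethyl (1-diazo-2-oxopropyl)phosphonate (1.2 equiv), K2CO3 (2 equiv), MeOH, rt
Reagents that add atoms: dimethyl (1-diazo-2-oxopropyl)phosphonate, COP(=O)(OC)C(=[N+]=[N-])C(C)=O (terminal alkyne carbon)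
Why: Ohira–Bestmann variant of the Seyferth–Gilbert homologation, in which the unmasked diazomethylphosphonate anion olefinates the aldehyde and loss of N2 with a 1,2-hydrogen shift gives the terminal alkyne, all under mild carbonate conditions and without palladium near the allylic ether.

Step 6
Reactants: 6 2-iodo-4-methoxy-3,5-bis(methoxymethoxy)phenyl acetate; 10 1-ethynyl-4-(3-methylbut-2-enyloxy)benzene; 11 carbon monoxide
Product: 14 6-methoxy-5,7-bis(methoxymethoxy)-4'-prenyloxyflavone, via ynone acetate 12 (not isolated), via enaminone 13 (not isolated)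
Conditions: PdCl2(dppf) (5 mol %), Et3N (3 equiv), CO (balloon to 5 bar), dioxane, 50–60 °C; then Et2NH (5 equiv), same pot, 50–60 °C
Reagents that add atoms: diethylamine, CCNCC (amino group of 13 only; none of it stays in 14)
Why: Pd(0) inserts into the C–I bond of 6 (the future C4a), CO migratory insertion gives the aroyl-palladium species, and base-assisted alkynyl transfer from 10 with reductive elimination forms C4a–C4 and C4–C3 in ynone 12, which is a copper-free carbonylative Sonogashira coupling. Diethylamine added to the same pot then adds to the ynone in conjugate fashion and removes the acetate, and in enaminone 13 the freed phenol oxygen attacks C2 and expels the amine in a 6-endo-trig addition–elimination that forms O1–C2 and closes ring C; taken together this is the known carbonylative annulation of 2-iodophenol derivatives with terminal alkynes to flavones. No stereocentre is created. Flavone rather than aurone closure is secured because the amine makes C2 the only electrophilic carbon of a vinylogous amide and so shuts the 5-exo path at C3, and 6-methoxy rather than 8-methoxy regiochemistry is secured because only the acetate oxygen can be unmasked while the other ortho oxygen stays a MOM ether. The acetate makes the arene less electron-rich for oxidative addition and keeps phenoxide and secondary amine away from the aroyl-palladium stage, which should suppress ester and amide formation and leaves no nucleophile to drive Pd-allyl cleavage of the prenyl ether at this mild temperature. The flanking OAc and OMOM groups will slow oxidative addition but favour CO insertion, so CO-free coupling should stay minor.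

Step 7
Reactants: 14 6-methoxy-5,7-bis(methoxymethoxy)-4'-prenyloxyflavone
Product: 17 3-hydroxy-6-methoxy-5,7-bis(methoxymethoxy)-4'-prenyloxyflavone, via 3-lithioflavone 15 (not isolated), via borate 16 (not isolated)
Conditions: B(Oi-Pr)3 (2 equiv), then commercial LDA (1.5 equiv) dropwise, THF, −78 °C; then 30 % aq. H2O2, 0 °C → rt
Reagents that add atoms: hydrogen peroxide, OO (O-3 of 17); triisopropyl borate, CC(C)OB(OC(C)C)OC(C)C (boron unit of 16 only); lithium diisopropylamide, [Li+].CC(C)[N-]C(C)C (lithium of 15 and 16 only)
Why: Deprotonation of a flavone at C3 by LDA (the vinylic C–H beside the lithium-binding C4 carbonyl is the kinetically most acidic site), borate trapping and boron-to-oxygen migration is a known flavone-to-flavonol sequence; borate already present in the flask captures the fragile anion before it can ring-open, and nucleophilic hydroperoxide leaves the electron-rich prenyl alkene alone, unlike dioxiranes or peracids.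

Step 8
Reactants: 17 3-hydroxy-6-methoxy-5,7-bis(methoxymethoxy)-4'-prenyloxyflavone
Product: 19 3,5,7-trihydroxy-6-methoxy-4'-prenyloxyflavone, via tris-silyl ether 18 (not isolated)
Conditions: TMSOTf (6 equiv), 2,2'-bipyridyl (9 equiv), MeCN, 0 °C → rt; then H2O, rt
Reagents that add atoms: trimethylsilyl triflate, C[Si](C)(C)OS(=O)(=O)C(F)(F)F (silyl groups of 18 only; none stays in 19)
Why: Silyl triflate/2,2'-bipyridyl cleavage of aromatic MOM ethers, in which the buffered silyl electrophile activates the acetal, bipyridyl carries off the methoxymethyl unit and the phenols emerge as TMS ethers that water hydrolyses, so no free strong acid meets the aryl prenyl ether, whose ionisation or hydration is the weak point of ordinary acidic MOM removal.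

Compound list
1 | 2-methoxyresorcinol (2-methoxybenzene-1,3-diol) | COc1c(O)cccc1O | starting material
2 | 2-methoxy-1,3-bis(methoxymethoxy)benzene | COCOc1cccc(OCOC)c1OC | intermediate
3 | 2-[4-methoxy-3,5-bis(methoxymethoxy)phenyl]-4,4,5,5-tetramethyl-1,3,2-dioxaborolane (not isolated) | COCOc1cc(B2OC(C)(C)C(C)(C)O2)cc(OCOC)c1OC | intermediate
4 | 4-methoxy-3,5-bis(methoxymethoxy)phenol | COCOc1cc(O)cc(OCOC)c1OC | intermediate
5 | 2-iodo-4-methoxy-3,5-bis(methoxymethoxy)phenol (not isolated) | COCOc1cc(O)c(I)c(OCOC)c1OC | intermediate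
6 | 2-iodo-4-methoxy-3,5-bis(methoxymethoxy)phenyl acetate | COCOc1cc(OC(C)=O)c(I)c(OCOC)c1OC | intermediate
7 | 4-hydroxybenzaldehyde | O=Cc1ccc(O)cc1 | starting material
8 | prenyl bromide (1-bromo-3-methylbut-2-ene) | CC(C)=CCBr | starting material
9 | 4-(3-methylbut-2-enyloxy)benzaldehyde | CC(C)=CCOc1ccc(C=O)cc1 | intermediate
10 | 1-ethynyl-4-(3-methylbut-2-enyloxy)benzene | C#Cc1ccc(OCC=C(C)C)cc1 | intermediate
11 | carbon monoxide | [C-]#[O+] | starting material
12 | 4-methoxy-3,5-bis(methoxymethoxy)-2-{3-[4-(3-methylbut-2-enyloxy)phenyl]prop-2-ynoyl}phenyl acetate (not isolated) | COCOc1cc(OC(C)=O)c(C(=O)C#Cc2ccc(OCC=C(C)C)cc2)c(OCOC)c1OC | intermediate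
13 | (E)-3-(diethylamino)-1-[2-hydroxy-5-methoxy-4,6-bis(methoxymethoxy)phenyl]-3-[4-(3-methylbut-2-enyloxy)phenyl]prop-2-en-1-one (not isolated; push–pull alkene, geometry labile, drawn E) | COCOc1cc(O)c(C(=O)/C=C(/N(CC)CC)c2ccc(OCC=C(C)C)cc2)c(OCOC)c1OC | intermediate
14 | 6-methoxy-5,7-bis(methoxymethoxy)-4'-prenyloxyflavone | COCOc1cc2oc(-c3ccc(OCC=C(C)C)cc3)cc(=O)c2c(OCOC)c1OC | intermediate
15 | 3-lithio-6-methoxy-5,7-bis(methoxymethoxy)-4'-prenyloxyflavone (not isolated) | COCOc1cc2oc(-c3ccc(OCC=C(C)C)cc3)c([Li])c(=O)c2c(OCOC)c1OC | intermediate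
16 | lithium triisopropoxy[6-methoxy-5,7-bis(methoxymethoxy)-4'-prenyloxyflavon-3-yl]borate (not isolated) | [Li+].COCOc1cc2oc(-c3ccc(OCC=C(C)C)cc3)c([B-](OC(C)C)(OC(C)C)OC(C)C)c(=O)c2c(OCOC)c1OC | intermediate
17 | 3-hydroxy-6-methoxy-5,7-bis(methoxymethoxy)-4'-prenyloxyflavone | COCOc1cc2oc(-c3ccc(OCC=C(C)C)cc3)c(O)c(=O)c2c(OCOC)c1OC | intermediate
18 | 6-methoxy-4'-prenyloxy-3,5,7-tris(trimethylsilyloxy)flavone (not isolated) | COc1c(O[Si](C)(C)C)cc2oc(-c3ccc(OCC=C(C)C)cc3)c(O[Si](C)(C)C)c(=O)c2c1O[Si](C)(C)C | intermediate
19 | 3,5,7-trihydroxy-6-methoxy-4'-prenyloxyflavone (achiral) | COc1c(O)cc2oc(-c3ccc(OCC=C(C)C)cc3)c(O)c(=O)c2c1O | target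

Total step count: 8. Longest linear sequence: 6 steps (steps 1, 2, 3, 6, 7 and 8, from 1 to 19).

Steps most likely to fail

Step 6. Oxidative addition at the doubly ortho-flanked, electron-rich C–I bond may be so slow that other processes take over. These are catalyst decay, reductive loss of iodine, early loss of the acetate and CO-free coupling. The fallback drops palladium and CO. It sets out from 5 (isolated by leaving out the acetylation in step 3) and from 10, and it comes back at 14. Alkyne 10 would be treated with n-BuLi (THF, −78 °C) and N-methoxy-N-methylcarbamoyl chloride to give the Weinreb amide N-methoxy-N-methyl-3-[4-(3-methylbut-2-enyloxy)phenyl]prop-2-ynamide F1. Iodophenol 5 would be deprotonated with NaH (THF, 0 °C), submitted to iodine–lithium exchange with n-BuLi (−78 °C) and combined with F1. This should give 1-[2-hydroxy-5-methoxy-4,6-bis(methoxymethoxy)phenyl]-3-[4-(3-methylbut-2-enyloxy)phenyl]prop-2-yn-1-one F2. Et2NH in EtOH at 50 °C should then close F2 through 13 to 14.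

Step 7. Three processes could erode the step: competing metalation at C8 between the two oxygens, β-elimination of the C3 anion with opening of ring C, and loss of boron by protonation before oxidation. The fallback builds the flavonol by oxidative chalcone cyclisation. It sets out from 5 (isolated as above) and from 9, and it comes back at 17. Compound 5 would be treated with NaH, then n-BuLi (THF, −78 °C), then N-methoxy-N-methylacetamide to give 1-[2-hydroxy-5-methoxy-4,6-bis(methoxymethoxy)phenyl]ethanone F3. Claisen–Schmidt condensation of F3 with 9 (KOH, EtOH, rt) should give (E)-1-[2-hydroxy-5-methoxy-4,6-bis(methoxymethoxy)phenyl]-3-[4-(3-methylbut-2-enyloxy)phenyl]prop-2-en-1-one F4. The Algar–Flynn–Oyamada reaction (H2O2, NaOH, MeOH, 0 °C → rt) should convert F4 into 17, with the prenyl alkene inert to alkaline peroxide. The alkoxy group ortho to the carbonyl is known to divert part of such chalcones towards five-ring closure, which is why this stays the second choice.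

Step 8. The prenyl ether may ionise or migrate from oxygen to carbon under the silyl electrophile, or the 7-O acetal may cleave incompletely. The fallback moves all acetal cleavage ahead of prenylation and ends with a base-labile deprotection. It sets out from 6 and comes back at 19.
- Compound 6, CO and commercial 1-(benzyloxy)-4-ethynylbenzene under the conditions of step 6 should give 4'-benzyloxy-6-methoxy-5,7-bis(methoxymethoxy)flavone F5.
- With no alkene present, dimethyldioxirane (acetone/CH2Cl2, 0 °C, then brief cat. p-TsOH) should give 4'-benzyloxy-3-hydroxy-6-methoxy-5,7-bis(methoxymethoxy)flavone F6.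
- HCl in MeOH at 50 °C should give 4'-benzyloxy-3,5,7-trihydroxy-6-methoxyflavone F7.
- Ac2O, pyridine and DMAP should give 3,5,7-triacetoxy-4'-benzyloxy-6-methoxyflavone F8.
- Hydrogenolysis (H2, Pd/C, EtOAc) should give 3,5,7-triacetoxy-4'-hydroxy-6-methoxyflavone F9.
- Mitsunobu etherification with prenol (PPh3, DIAD, THF, 0 °C) should give 3,5,7-triacetoxy-6-methoxy-4'-prenyloxyflavone F10.
- Methanolysis of F10 (K2CO3, MeOH, argon, 0 °C → rt) should release 19.

Further compounds
F1 | step 6 | N-methoxy-N-methyl-3-[4-(3-methylbut-2-enyloxy)phenyl]prop-2-ynamide | CON(C)C(=O)C#Cc1ccc(OCC=C(C)C)cc1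
F2 | step 6 | 1-[2-hydroxy-5-methoxy-4,6-bis(methoxymethoxy)phenyl]-3-[4-(3-methylbut-2-enyloxy)phenyl]prop-2-yn-1-one | COCOc1cc(O)c(C(=O)C#Cc2ccc(OCC=C(C)C)cc2)c(OCOC)c1OC
F3 | step 7 | 1-[2-hydroxy-5-methoxy-4,6-bis(methoxymethoxy)phenyl]ethanone | COCOc1cc(O)c(C(C)=O)c(OCOC)c1OC
F4 | step 7 | (E)-1-[2-hydroxy-5-methoxy-4,6-bis(methoxymethoxy)phenyl]-3-[4-(3-methylbut-2-enyloxy)phenyl]prop-2-en-1-one | COCOc1cc(O)c(C(=O)/C=C/c2ccc(OCC=C(C)C)cc2)c(OCOC)c1OC
F5 | step 8 | 4'-benzyloxy-6-methoxy-5,7-bis(methoxymethoxy)flavone | COCOc1cc2oc(-c3ccc(OCc4ccccc4)cc3)cc(=O)c2c(OCOC)c1OC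
F6 | step 8 | 4'-benzyloxy-3-hydroxy-6-methoxy-5,7-bis(methoxymethoxy)flavone | COCOc1cc2oc(-c3ccc(OCc4ccccc4)cc3)c(O)c(=O)c2c(OCOC)c1OC
F7 | step 8 | 4'-benzyloxy-3,5,7-trihydroxy-6-methoxyflavone | COc1c(O)cc2oc(-c3ccc(OCc4ccccc4)cc3)c(O)c(=O)c2c1O
F8 | step 8 | 3,5,7-triacetoxy-4'-benzyloxy-6-methoxyflavone | COc1c(OC(C)=O)cc2oc(-c3ccc(OCc4ccccc4)cc3)c(OC(C)=O)c(=O)c2c1OC(C)=O
F9 | step 8 | 3,5,7-triacetoxy-4'-hydroxy-6-methoxyflavone | COc1c(OC(C)=O)cc2oc(-c3ccc(O)cc3)c(OC(C)=O)c(=O)c2c1OC(C)=O
F10 | step 8 | 3,5,7-triacetoxy-6-methoxy-4'-prenyloxyflavone | COc1c(OC(C)=O)cc2oc(-c3ccc(OCC=C(C)C)cc3)c(OC(C)=O)c(=O)c2c1OC(C)=O
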